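**Direct plan and its weak points**

A direct plan would allylate propane-1,3-diol in two directions to the C2-symmetric diene diol A1 and close both allyl groups onto Boc carbonates to give the bis(iodomethyl) bis-carbonate A2. It would then attach the lipid end by a nickel-hydride hydroalkylation of oct-1-ene at one C–I bond (A3), acylate the other C–I bond reductively with methyl malonyl chloride (A4), and end with carbonate methanolysis and lactonisation.
- The one-sided hydroalkylation of A2 would be weak: the two C–I bonds are identical, so the mono-product is statistical at best and needs recycling, and the β-oxygenated iodide can lose its carbonate by β-elimination at nickel.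
- The reductive acylation A3 → A4 would be weak: an enolisable malonyl chloride (ketene formation), an acidic β-keto ester product and again a β-oxygenated alkyl–metal, all on the most advanced intermediate.
- The Boc/iodocarbonate stretch A1 → A2 would be weak: two Boc groups and two iodine atoms are installed only to be excised, and cyclic carbonate formation competes with the double acylation.

**Retrosynthetic overview of the new route**

- C3–C9 of the target, with C5 (R) and C7 (R), is the statin side chain. It is bought as the commercial atorvastatin nitrile 1: the dioxane oxygens are O5 and O7, the ester carbon is C3, the nitrile carbon is C9.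
- Key disconnection C10–C11: the C9 methyl ketone 6 and decanal are joined by a boron aldol in which O7 at C7 relays to C11 (1,5-anti). The boron aldolate is reduced in the same flask, so C11 relays to C9 (1,3-syn). Both missing stereocentres and the whole C11–C20 chain arrive in one operation.
- The only ring, the C1–O–C5 4-hydroxy-5,6-dihydropyran-2-one, closes last. A temporary C3–O7 δ-lactone (not in the target) activates C3 for Claisen extension by C1–C2 and is opened again when an acylketene is captured by O5.
- Nothing symmetric is desymmetrised, no β-oxygenated halide meets a low-valent metal, and no atoms are added only to be removed.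

Key step: step 4

Remark: the target is treated as the 4-hydroxy enol tautomer of the 6-substituted oxane-2,4-dione; the two interconvert. Carbons are numbered C1 (lactone carbonyl) to C20 along the chain.

**Route**

Step 1
Reactants: 1 tert-butyl 2-[(4R,6R)-6-(cyanomethyl)-2,2-dimethyl-1,3-dioxan-4-yl]acetate
Product: 3 tert-butyl 2-[(4R,6S)-2,2-dimethyl-6-(2-oxoethyl)-1,3-dioxan-4-yl]acetate, via N-alumanyl aldimine 2 (not isolated)
Conditions: i-Bu2AlH (1.15 equiv), PhMe, −78 °C; then H2O, aq. potassium sodium tartrate, 0 °C → rt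
Reagents that add atoms: water, O
Why: Partial hydride reduction of the nitrile stops at the N-alumanyl aldimine, which is hydrolysed on work-up; at −78 °C with a slight excess the hindered tert-butyl ester should stay intact, and no stereocentre is touched (the label at C7 changes only through the priorities).

Step 2
Reactants: 3 tert-butyl 2-[(4R,6S)-2,2-dimethyl-6-(2-oxoethyl)-1,3-dioxan-4-yl]acetate
Product: 5 tert-butyl 2-[(4R,6R)-6-(2-hydroxypropyl)-2,2-dimethyl-1,3-dioxan-4-yl]acetate (both carbinol epimers), via bromomagnesium alkoxide 4 (not isolated)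
Conditions: MeMgBr (1.2 equiv), THF, −78 °C; then H2O
Reagents that add atoms: methylmagnesium bromide, C[Mg]Br
Why: Grignard addition to the aldehyde is far faster than attack on the tert-butyl ester at −78 °C and brings in C10; the new carbinol centre is left as a mixture because the next step erases it.

Step 3
Reactants: 5 tert-butyl 2-[(4R,6R)-6-(2-hydroxypropyl)-2,2-dimethyl-1,3-dioxan-4-yl]acetate (both carbinol epimers)
Product: 6 tert-butyl 2-[(4R,6S)-2,2-dimethyl-6-(2-oxopropyl)-1,3-dioxan-4-yl]acetate
Conditions: n-Pr4N[RuO4] (5 mol%), NMO (1.5 equiv), 4 Å MS, CH2Cl2, rt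
Reagents that add atoms: none
Why: Ley–Griffith oxidation of the secondary alcohol under neutral conditions should give the C9 methyl ketone without β-elimination of O7 and without touching the acetonide or the ester.

Step 4
Reactants: 6 tert-butyl 2-[(4R,6S)-2,2-dimethyl-6-(2-oxopropyl)-1,3-dioxan-4-yl]acetate; 7 decanal
Product: 10 tert-butyl 2-[(4R,6R)-6-[(2S,4S)-2,4-dihydroxytridecyl]-2,2-dimethyl-1,3-dioxan-4-yl]acetate, via boron enolate 8 (not isolated), via boron aldolate 9 (not isolated)
Conditions: c-Hex2BCl (1.4 equiv), Et3N (1.6 equiv), Et2O, 0 °C; 7 (1.3 equiv), −78 → −20 °C; LiBH4 (3 equiv, THF), −78 °C; then MeOH, pH 7 buffer, 30% H2O2, 0 °C → rt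
Reagents that add atoms: none
Why: Kinetic enolisation of 6 at the C10 methyl group gives boron enolate 8, which adds to decanal to form the C10–C11 bond, and the chelated boron aldolate 9 is reduced in the same flask by external hydride before oxidative release of the diol. The closest known reaction types are the 1,5-anti boron aldol of β-alkoxy methyl ketones and the one-pot boron aldol/LiBH4 reduction to 1,3-syn diols (a Narasaka–Prasad-type reduction of the aldolate). No ring is closed in this step. C11 (S) is controlled by C7 through its ether oxygen O7: in the favoured boat transition state the formyl hydrogen of decanal contacts O7, which leads to the 1,5-anti product. C9 (S) is controlled by C11: hydride adds to the six-membered O–B–O chelate of 9 on the face that gives the 1,3-syn diol. The step needs enolisation at the methyl group and not at C8 (secured by the bulky borane and amine), a β-oxygen that is an alkyl ether and not a silyl ether (O7 of the acetonide qualifies), and a tert-butyl ester that is neither enolised nor reduced at −78 °C.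

Step 5
Reactants: 10 tert-butyl 2-[(4R,6R)-6-[(2S,4S)-2,4-dihydroxytridecyl]-2,2-dimethyl-1,3-dioxan-4-yl]acetate
Product: 12 (4R,6R)-6-[(2S,4S)-2,4-dihydroxytridecyl]-4-hydroxyoxan-2-one, via tetrahydroxy acid 11 (not isolated)
Conditions: TFA/CH2Cl2 (1:4), H2O (5 equiv), 0 °C → rt; evaporate; PhMe, 80 °C
Reagents that add atoms: none
Why: Acidolysis removes the acetonide and the tert-butyl group, and the freed C7 hydroxyl closes a six-membered δ-lactone onto the C3 carboxyl (6-exo-trig), which turns the inert tert-butyl ester into a reactive acyl donor; no stereocentre is touched.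

Step 6
Reactants: 12 (4R,6R)-6-[(2S,4S)-2,4-dihydroxytridecyl]-4-hydroxyoxan-2-one; 13 tert-butyl acetate
Product: 18 (6R)-4-hydroxy-6-[(2R,4S,6S)-2,4,6-trihydroxypentadecyl]-5,6-dihydro-2H-pyran-2-one, via lithium enolate 14 (not isolated), via hemiketal 15 (not isolated), via open keto ester 16 (not isolated), via acylketene 17 (not isolated)
Conditions: LiN(i-Pr)2 (6.5 equiv), 13 (7 equiv), THF, −78 °C; 12, −78 → −40 °C; AcOH, −78 °C, aqueous work-up; crude in PhMe (0.01 M), 110 °C
Reagents that add atoms: none
Why: Crossed Claisen condensation followed by thermal acylketene lactonisation: excess enolate 14 first converts the three hydroxyls into lithium alkoxides and then adds to the lactone carbonyl C3, the tetrahedral adduct resisting a second addition until the quench releases hemiketal 15 and its open form 16, whose β-keto tert-butyl ester loses 2-methylpropan-2-ol on heating to acylketene 17, which the C5 hydroxyl captures in a six-membered closure under neutral conditions that leave all four stereocentres untouched.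

**Compound list**

1 | tert-butyl 2-[(4R,6R)-6-(cyanomethyl)-2,2-dimethyl-1,3-dioxan-4-yl]acetate | N#CC[C@@H]1C[C@H](CC(=O)OC(C)(C)C)OC(C)(C)O1 | starting material
2 | N-(diisobutylalumanyl) aldimine of aldehyde 3 (dioxane centres as in 1) | CC(C)C[Al](CC(C)C)N=CC[C@@H]1C[C@H](CC(=O)OC(C)(C)C)OC(C)(C)O1 | intermediate (not isolated)
3 | tert-butyl 2-[(4R,6S)-2,2-dimethyl-6-(2-oxoethyl)-1,3-dioxan-4-yl]acetate | O=CC[C@@H]1C[C@H](CC(=O)OC(C)(C)C)OC(C)(C)O1 | intermediate
4 | bromomagnesium alkoxide of alcohol 5 | CC(O[Mg]Br)C[C@@H]1C[C@H](CC(=O)OC(C)(C)C)OC(C)(C)O1 | intermediate (not isolated)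
5 | tert-butyl 2-[(4R,6R)-6-(2-hydroxypropyl)-2,2-dimethyl-1,3-dioxan-4-yl]acetate (both carbinol epimers) | CC(O)C[C@@H]1C[C@H](CC(=O)OC(C)(C)C)OC(C)(C)O1 | intermediate
6 | tert-butyl 2-[(4R,6S)-2,2-dimethyl-6-(2-oxopropyl)-1,3-dioxan-4-yl]acetate | CC(=O)C[C@@H]1C[C@H](CC(=O)OC(C)(C)C)OC(C)(C)O1 | intermediate
7 | decanal | CCCCCCCCCC=O | starting material
8 | dicyclohexylboron enolate of ketone 6 (C9–O–B, C9=C10 terminal) | C=C(OB(C1CCCCC1)C1CCCCC1)C[C@@H]1C[C@H](CC(=O)OC(C)(C)C)OC(C)(C)O1 | intermediate (not isolated)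
9 | dicyclohexylboron aldolate (C11 S O-boryl, C9 ketone) | CCCCCCCCC[C@H](OB(C1CCCCC1)C1CCCCC1)CC(=O)C[C@@H]1C[C@H](CC(=O)OC(C)(C)C)OC(C)(C)O1 | intermediate (not isolated)
10 | tert-butyl 2-[(4R,6R)-6-[(2S,4S)-2,4-dihydroxytridecyl]-2,2-dimethyl-1,3-dioxan-4-yl]acetate | CCCCCCCCC[C@H](O)C[C@H](O)C[C@@H]1C[C@H](CC(=O)OC(C)(C)C)OC(C)(C)O1 | intermediate
11 | (3R,5R,7S,9S)-3,5,7,9-tetrahydroxyoctadecanoic acid | CCCCCCCCC[C@H](O)C[C@H](O)C[C@@H](O)C[C@@H](O)CC(=O)O | intermediate (not isolated)
12 | (4R,6R)-6-[(2S,4S)-2,4-dihydroxytridecyl]-4-hydroxyoxan-2-one | CCCCCCCCC[C@H](O)C[C@H](O)C[C@@H]1C[C@@H](O)CC(=O)O1 | intermediate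
13 | tert-butyl acetate | CC(=O)OC(C)(C)C | starting material
14 | lithium 1-tert-butoxyethen-1-olate | [Li+].C=C([O-])OC(C)(C)C | intermediate (not isolated)
15 | tert-butyl 2-[(4R,6R)-6-[(2S,4S)-2,4-dihydroxytridecyl]-2,4-dihydroxyoxan-2-yl]acetate (both anomers) | CCCCCCCCC[C@H](O)C[C@H](O)C[C@@H]1C[C@@H](O)CC(O)(CC(=O)OC(C)(C)C)O1 | intermediate (not isolated)
16 | tert-butyl (5R,7R,9S,11S)-5,7,9,11-tetrahydroxy-3-oxoicosanoate | CCCCCCCCC[C@H](O)C[C@H](O)C[C@@H](O)C[C@@H](O)CC(=O)CC(=O)OC(C)(C)C | intermediate (not isolated)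
17 | (5R,7R,9S,11S)-5,7,9,11-tetrahydroxy-3-oxoicos-1-en-1-one (acylketene) | CCCCCCCCC[C@H](O)C[C@H](O)C[C@@H](O)C[C@@H](O)CC(=O)C=C=O | intermediate (not isolated)
18 | (6R)-4-hydroxy-6-[(2R,4S,6S)-2,4,6-trihydroxypentadecyl]-5,6-dihydro-2H-pyran-2-one | CCCCCCCCC[C@H](O)C[C@H](O)C[C@@H](O)C[C@@H]1CC(O)=CC(=O)O1 | target

**Count and risks**

Total step count: 6. Longest linear sequence: 6 steps (1 → 18).

Steps most likely to fail:

1. Step 4. The facial selectivity at C11 may be poor if the dioxane oxygen O7 relays the 1,5-induction less well than a simple alkyl ether, or the in situ reduction may be incomplete. Fallback: the route sets out from aldehyde 3 and comes back at diol 10, forming C9–C10 instead of C10–C11. Undecan-2-one F1 would be converted (LiN(i-Pr)2, Me3SiCl, THF, −78 °C) into trimethyl(undec-1-en-2-yloxy)silane F2. A Mukaiyama aldol of F2 with 3 (BF3·OEt2, CH2Cl2, −78 °C) through the open, dipole-minimised transition state should set C9 1,3-anti to C7 and give the β-hydroxy ketone tert-butyl 2-[(4R,6R)-6-[(2R)-2-hydroxy-4-oxotridecyl]-2,2-dimethyl-1,3-dioxan-4-yl]acetate F3. A Narasaka–Prasad reduction (Et2BOMe, NaBH4, THF/MeOH, −78 °C) would then set C11 syn to C9 and deliver 10.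

2. Step 6. The three lithium alkoxides may make the lactone insoluble or favour enolisation of the lactone over addition, and the thermal closure may compete with dehydration of the hemiketal. Fallback: the route sets out from lactone 12 and comes back at hemiketal 15. Silylation (Et3SiOTf, 2,6-lutidine, CH2Cl2, 0 °C) would give the tris(triethylsilyl) ether of lactone 12 F4. Claisen addition of enolate 14 (2 equiv, THF, −78 °C) would give the tris(triethylsilyl) ether of hemiketal 15 F5. Desilylation (HF·pyridine, THF/pyridine, 0 °C) would release 15, which is heated as in step 6.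

3. Step 1. Over-reduction may occur, either at the tert-butyl ester or of the aldimine to the amine. Fallback: the route sets out from nitrile 1 and comes back at methyl ketone 6, building C10 by C–C bond formation at the nitrile with a zinc enolate that ignores esters. A Blaise reaction of 1 with benzyl bromoacetate (Zn dust, Me3SiCl cat., THF, reflux, slow addition; aq. K2CO3 work-up) would give the benzyl (Z)-β-enamino ester of nitrile 1 F6. Mild hydrolysis (aq. citric acid, THF, rt) would give the benzyl β-keto ester F7. Hydrogenolysis (H2, Pd/C, EtOAc) would give the β-keto acid F8, which loses CO2 on warming to give 6.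

**Further compounds**

F1 | step 4 | undecan-2-one | CCCCCCCCCC(C)=O
F2 | step 4 | trimethyl(undec-1-en-2-yloxy)silane | CCCCCCCCCC(=C)O[Si](C)(C)C
F3 | step 4 | tert-butyl 2-[(4R,6R)-6-[(2R)-2-hydroxy-4-oxotridecyl]-2,2-dimethyl-1,3-dioxan-4-yl]acetate | CCCCCCCCCC(=O)C[C@H](O)C[C@@H]1C[C@H](CC(=O)OC(C)(C)C)OC(C)(C)O1
F4 | step 6 | tris(triethylsilyl) ether of lactone 12 (all centres as in 12) | CCCCCCCCC[C@H](O[Si](CC)(CC)CC)C[C@H](O[Si](CC)(CC)CC)C[C@@H]1C[C@@H](O[Si](CC)(CC)CC)CC(=O)O1
F5 | step 6 | tris(triethylsilyl) ether of hemiketal 15 (both anomers) | CCCCCCCCC[C@H](O[Si](CC)(CC)CC)C[C@H](O[Si](CC)(CC)CC)C[C@@H]1C[C@@H](O[Si](CC)(CC)CC)CC(O)(CC(=O)OC(C)(C)C)O1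
F6 | step 1 | benzyl (Z)-3-amino-4-[6-(2-tert-butoxy-2-oxoethyl)-2,2-dimethyl-1,3-dioxan-4-yl]but-2-enoate (dioxane centres as in 1) | N/C(C[C@@H]1C[C@H](CC(=O)OC(C)(C)C)OC(C)(C)O1)=C\C(=O)OCc1ccccc1
F7 | step 1 | benzyl 4-[6-(2-tert-butoxy-2-oxoethyl)-2,2-dimethyl-1,3-dioxan-4-yl]-3-oxobutanoate (dioxane centres as in 1) | O=C(CC(=O)OCc1ccccc1)C[C@@H]1C[C@H](CC(=O)OC(C)(C)C)OC(C)(C)O1
F8 | step 1 | 4-[6-(2-tert-butoxy-2-oxoethyl)-2,2-dimethyl-1,3-dioxan-4-yl]-3-oxobutanoic acid (dioxane centres as in 1) | OC(=O)CC(=O)C[C@@H]1C[C@H](CC(=O)OC(C)(C)C)OC(C)(C)O1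
A1 | direct plan | (4S,6S)-nona-1,8-diene-4,6-diol | C=CC[C@H](O)C[C@@H](O)CC=C
A2 | direct plan | 4,4'-methylenebis[(4R,6R)-6-(iodomethyl)-1,3-dioxan-2-one] | IC[C@H]1C[C@@H](C[C@@H]2C[C@H](CI)OC(=O)O2)OC(=O)O1
A3 | direct plan | (4R,6R)-6-(iodomethyl)-4-{[(4S,6S)-6-nonyl-2-oxo-1,3-dioxan-4-yl]methyl}-1,3-dioxan-2-one | CCCCCCCCC[C@H]1C[C@@H](C[C@@H]2C[C@H](CI)OC(=O)O2)OC(=O)O1
A4 | direct plan | methyl 4-[(4R,6R)-6-{[(4S,6S)-6-nonyl-2-oxo-1,3-dioxan-4-yl]methyl}-2-oxo-1,3-dioxan-4-yl]-3-oxobutanoate | CCCCCCCCC[C@H]1C[C@@H](C[C@@H]2C[C@H](CC(=O)CC(=O)OC)OC(=O)O2)OC(=O)O1
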